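**Retrosynthetic overview**

1. Last event, in one flask: the O1–C2 bond of the pyranone ring is made by a catalyst-controlled intramolecular oxa-Michael addition of a phenol to an alkylidene β-keto ester, used as its E/Z mixture; the temporary ester on C3 is then cut out as CO2 and isobutene.
2. Before that: C2=C3 by Knoevenagel condensation of a 2-hydroxyaryl β-keto tert-butyl ester with veratraldehyde; the keto ester by C-tert-butoxycarbonylation of 6-hydroxy-2,3,4-trimethoxyacetophenone; the ketone by ortho-acetylation of 3,4,5-trimethoxyphenol.
3. Enabling feature: in the pyranone ring, O1 is a phenol oxygen of ring A (on C8a) ortho to the C4 acyl carbon (on C4a), and the O1–C2 bond lies β to the C4 ketone, so the ring is an oxa-Michael retron. C3 is a bare CH2 between C4=O and the stereogenic C2, so it can carry a CO2tBu group that activates the acceptor, gives a chiral hydrogen-bond catalyst a two-point handle, and is removed without trace.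
4. Ring order: rings A (trimethoxybenzene) and B (dimethoxybenzene) are bought as arenes; the pyranone ring C (O1, C2, C3, C4, C4a, C8a) is the only ring made and is closed last, with C2 set in the same operation.

Key step: step 4

Assumption: the cinchona epi-amino thiourea is used as the pseudoenantiomer that gives the 2S series with this substrate class. The sense is to be confirmed on the first run (CD, chiral HPLC).

**Step 1**
Reactants: 1 3,4,5-trimethoxyphenol
Product: 2 1-(6-hydroxy-2,3,4-trimethoxyphenyl)ethan-1-one
Conditions: AcOH, BF3·OEt2 (3 equiv), 90 °C; then H2O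
Reagents that add atoms: acetic acid, CC(=O)O
Why: Friedel–Crafts (Fries-type) C-acetylation of an electron-rich phenol promoted by BF3, in which the two positions ortho to the hydroxyl are the only free ring carbons and are equivalent by symmetry, so a single regioisomer must result, and the product is held as its BF2 chelate, which should stop a second acylation.

**Step 2**
Reactants: 2 1-(6-hydroxy-2,3,4-trimethoxyphenyl)ethan-1-one
Product: 3 tert-butyl 3-(6-hydroxy-2,3,4-trimethoxyphenyl)-3-oxopropanoate
Conditions: LiHMDS (3.2 equiv), THF, −78 °C; Boc2O (1.1 equiv), −78 to 0 °C; cold 1 M HCl quench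
Reagents that add atoms: di-tert-butyl dicarbonate (Boc2O), CC(C)(C)OC(=O)OC(=O)OC(C)(C)C
Why: Claisen-type C-acylation of the lithium enolate in the phenoxide/enolate dianion, in which the third equivalent of base stores the product as its stabilised β-keto ester enolate so that it is not acylated again, and any aryl tert-butyl carbonate formed at the phenoxide oxygen should pass its Boc group to the neighbouring enolate carbon with loss of the better phenoxide leaving group (Baker–Venkataraman-type transfer).

**Step 3**
Reactants: 3 tert-butyl 3-(6-hydroxy-2,3,4-trimethoxyphenyl)-3-oxopropanoate; 4 3,4-dimethoxybenzaldehyde (veratraldehyde)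
Product: 5 tert-butyl 3-(3,4-dimethoxyphenyl)-2-(6-hydroxy-2,3,4-trimethoxybenzoyl)prop-2-enoate (E/Z mixture, used as such)
Conditions: piperidine (10 mol %), AcOH (10 mol %), 4 Å MS, toluene, rt
Reagents that add atoms: none
Why: Knoevenagel condensation of the doubly activated methylene with the aldehyde through its piperidinium iminium ion, with water taken up by the sieves; no stereocentre is formed, the alkene geometry need not be controlled because step 4 is stereoconvergent, and the buffered amine salt at room temperature should leave the ketone-chelated phenol uncyclised.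

**Step 4**
Reactants: 5 tert-butyl 3-(3,4-dimethoxyphenyl)-2-(6-hydroxy-2,3,4-trimethoxybenzoyl)prop-2-enoate (E/Z mixture)
Product: 8 (2S)-5,6,7,3',4'-pentamethoxyflavanone, via (2S)-flavanone-3-carboxylic tert-butyl ester 6 (not isolated), via (2S)-flavanone-3-carboxylic acid 7 (not isolated)
Conditions: the N-[3,5-bis(trifluoromethyl)phenyl]thiourea of 9-amino(9-deoxy)epi-quinine or of 9-amino(9-deoxy)epi-quinidine (10 mol %, whichever pseudoenantiomer delivers the drawn configuration), toluene, −25 °C; then TsOH·H2O (0.5 equiv), 80 °C, same flask
Reagents that add atoms: none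
Why: The quinuclidine nitrogen of the bifunctional catalyst deprotonates the phenol while the thiourea binds the 1,3-dicarbonyl unit, so the phenoxide oxygen adds to the benzylidene carbon in an intramolecular oxa-Michael addition that closes the pyranone ring in the 6-endo-trig mode; TsOH then cleaves the tert-butyl ester and the β-keto acid decarboxylates at 80 °C. The closest known reaction type is the cinchona-thiourea-catalysed asymmetric oxa-Michael cyclisation of 2-hydroxyaryl alkylidene β-keto esters with acidic decarboxylation in the same pot. The only new stereocentre, C2, is set under catalyst control, the chiral ion pair exposing one enantiotopic face of the benzylidene carbon to the tethered phenoxide. The step is stereoconvergent: the E and Z alkylidenes should interconvert under the amine catalyst through reversible conjugate addition to the doubly activated alkene faster than either cyclises, and the C3 epimers and enol of 6 all collapse to one compound once C3 becomes CH2. The selectivity needed is enantiofacial control together with suppression of the racemising retro-oxa-Michael pathway, and the C3 ester secures both: it gives two-point binding to the thiourea, makes the acceptor reactive at −25 °C and traps the adduct as a stabilised β-keto ester enol, while the ester is removed under acid, where base-type ring opening of the flavanone is slow.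

**Compound list**

1 | 3,4,5-trimethoxyphenol | COc1cc(O)cc(OC)c1OC | starting material
2 | 1-(6-hydroxy-2,3,4-trimethoxyphenyl)ethan-1-one | CC(=O)c1c(O)cc(OC)c(OC)c1OC | intermediate
3 | tert-butyl 3-(6-hydroxy-2,3,4-trimethoxyphenyl)-3-oxopropanoate | CC(C)(C)OC(=O)CC(=O)c1c(O)cc(OC)c(OC)c1OC | intermediate
4 | 3,4-dimethoxybenzaldehyde (veratraldehyde) | COc1ccc(C=O)cc1OC | starting material
5 | tert-butyl 3-(3,4-dimethoxyphenyl)-2-(6-hydroxy-2,3,4-trimethoxybenzoyl)prop-2-enoate, E/Z mixture | COc1ccc(C=C(C(=O)OC(C)(C)C)C(=O)c2c(O)cc(OC)c(OC)c2OC)cc1OC | intermediate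
6 | tert-butyl (2S)-2-(3,4-dimethoxyphenyl)-5,6,7-trimethoxy-4-oxochromane-3-carboxylate, C3 epimers in equilibrium with the enol | COc1ccc([C@@H]2C(C(=O)OC(C)(C)C)C(=O)c3c(cc(OC)c(OC)c3OC)O2)cc1OC | intermediate (not isolated)
7 | (2S)-2-(3,4-dimethoxyphenyl)-5,6,7-trimethoxy-4-oxochromane-3-carboxylic acid, C3 epimers | COc1ccc([C@@H]2C(C(=O)O)C(=O)c3c(cc(OC)c(OC)c3OC)O2)cc1OC | intermediate (not isolated)
8 | (2S)-5,6,7,3',4'-pentamethoxyflavanone, i.e. (2S)-2-(3,4-dimethoxyphenyl)-5,6,7-trimethoxychroman-4-one | COc1ccc([C@@H]2CC(=O)c3c(cc(OC)c(OC)c3OC)O2)cc1OC | target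

Total step count: 4. Longest linear sequence: 4 steps (1 → 2 → 3 → 5 → 8); aldehyde 4 enters at step 3.

**Steps most likely to fail**

Step 4 (key step). Enantiopurity may be lost in three ways: weak enantiofacial discrimination for this electron-rich benzylidene next to a di-ortho-substituted aryl ketone; incomplete equilibration of the geometric isomers before cyclisation; or reversible ring opening and reclosure during the hot acidic decarboxylation, helped by the electron-rich B ring. The fallback sets out from 2 and comes back at 8, and sets the stereocentre by C–C bond formation on a finished pyranone ring. Ketone 2 is heated with N,N-dimethylformamide dimethyl acetal (toluene, 100 °C) to give the enaminone (E)-3-(dimethylamino)-1-(6-hydroxy-2,3,4-trimethoxyphenyl)prop-2-en-1-one F1. This closes with loss of dimethylamine (conc. HCl, CH2Cl2, rt) to 5,6,7-trimethoxy-4H-chromen-4-one F2. Palladium-catalysed asymmetric conjugate addition of (3,4-dimethoxyphenyl)boronic acid to F2 [Pd(OCOCF3)2, t-BuPyOx of the hand that gives the 2S series, NH4PF6, H2O, ClCH2CH2Cl, 60 °C] should then give 8 directly under non-basic conditions.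

Step 3. The free phenol may cyclise prematurely under the amine during the condensation, giving racemic 6 that would be carried on and lower the enantiopurity; the condensation may also stall because the electron-rich aldehyde is a poor electrophile and cannot be forced thermally without this cyclisation. The fallback sets out from 2 and comes back at 5, with the phenol masked throughout. Allyl bromide, K2CO3, DMF gives 1-[6-(allyloxy)-2,3,4-trimethoxyphenyl]ethan-1-one F3. LiHMDS (2.2 equiv) and Boc2O give tert-butyl 3-[6-(allyloxy)-2,3,4-trimethoxyphenyl]-3-oxopropanoate F4. Condensation with 4 (piperidine, AcOH, toluene, Dean–Stark), which can now be driven hard, gives tert-butyl 2-[6-(allyloxy)-2,3,4-trimethoxybenzoyl]-3-(3,4-dimethoxyphenyl)prop-2-enoate F5. Pd(PPh3)4 (cat.) with N-methylaniline as allyl acceptor (THF, rt) frees the phenol without base and gives 5.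

Step 2. Acylation may occur at the phenoxide oxygen or twice, or the dianion may close onto the new ester with loss of tert-butoxide to a 4-hydroxycoumarin. The fallback sets out from 1 and comes back at 3, and builds the keto ester by aldol addition and oxidation instead of enolate acylation. Vilsmeier–Haack formylation of 1 (POCl3, DMF; aq. NaOAc) gives 6-hydroxy-2,3,4-trimethoxybenzaldehyde F6. Addition of the lithium enolate of tert-butyl acetate (LDA, 2.5 equiv, THF, −78 °C) gives racemic tert-butyl 3-hydroxy-3-(6-hydroxy-2,3,4-trimethoxyphenyl)propanoate F7. Oxidation of the benzylic alcohol (activated MnO2, CH2Cl2, rt) gives 3.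

**Further compounds**

F1 | step 4 | (E)-3-(dimethylamino)-1-(6-hydroxy-2,3,4-trimethoxyphenyl)prop-2-en-1-one | CN(C)/C=C/C(=O)c1c(O)cc(OC)c(OC)c1OC
F2 | step 4 | 5,6,7-trimethoxy-4H-chromen-4-one | COc1cc2occc(=O)c2c(OC)c1OC
F3 | step 3 | 1-[6-(allyloxy)-2,3,4-trimethoxyphenyl]ethan-1-one | CC(=O)c1c(OCC=C)cc(OC)c(OC)c1OC
F4 | step 3 | tert-butyl 3-[6-(allyloxy)-2,3,4-trimethoxyphenyl]-3-oxopropanoate | CC(C)(C)OC(=O)CC(=O)c1c(OCC=C)cc(OC)c(OC)c1OC
F5 | step 3 | tert-butyl 2-[6-(allyloxy)-2,3,4-trimethoxybenzoyl]-3-(3,4-dimethoxyphenyl)prop-2-enoate, E/Z mixture | COc1ccc(C=C(C(=O)OC(C)(C)C)C(=O)c2c(OCC=C)cc(OC)c(OC)c2OC)cc1OC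
F6 | step 2 | 6-hydroxy-2,3,4-trimethoxybenzaldehyde | O=Cc1c(O)cc(OC)c(OC)c1OC
F7 | step 2 | tert-butyl 3-hydroxy-3-(6-hydroxy-2,3,4-trimethoxyphenyl)propanoate, racemic | CC(C)(C)OC(=O)CC(O)c1c(O)cc(OC)c(OC)c1OC
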